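## Retrosynthetic overview

1. Target 14 ⇐ 13 by hydrogenolysis of five benzyl ethers and of a blocking bromide at C8 of the flavone.
2. 13 ⇐ open-chain chalcone/β-diketone 11 by closing both pyranone rings in one flask: enantioselective oxa-Michael addition (flavanone ring C, sets C2 as S), then cyclodehydration (flavone ring C).
3. 11 ⇐ Claisen–Schmidt condensation of biaryl aldehyde 8 with acetophenone 10 (flavanone ring A).
4. 8 ⇐ Suzuki coupling of iodide 5 with the boronate from bromoaldehyde 6 (ring B). 5 ⇐ acetophenone 1 by bromination (blocks the site ortho to OH), iodination para to the only free OH (fixes the 6-linkage) and C-aroylation with 4.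
5. Ring order: the four benzene rings are bought; the two heterocycles are made last, together.

Assumption: 1, 4, 6 and 9 are bought as catalogue compounds; the biaryl axis carries only three ortho substituents and is treated as freely rotating, so C2 of the flavanone is the only stereo-element.

## Route

Step 1
Reactants: 1 1-[2,4-bis(benzyloxy)-6-hydroxyphenyl]ethanone
Product: 2 1-[4,6-bis(benzyloxy)-3-bromo-2-hydroxyphenyl]ethanone
Conditions: NBS (1.0 equiv), CH2Cl2, 0 °C to rt
Reagents that add atoms: N-bromosuccinimide, O=C1CCC(=O)N1Br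
Why: Electrophilic aromatic bromination goes ortho to the chelated phenol (C3), the site that reacts first in 2-hydroxy-4,6-dialkoxyacetophenones, and so blocks the position that would otherwise lead to the 8-linked flavone.

Step 2
Reactants: 2 1-[4,6-bis(benzyloxy)-3-bromo-2-hydroxyphenyl]ethanone
Product: 3 1-[4,6-bis(benzyloxy)-3-bromo-2-hydroxy-5-iodophenyl]ethanone
Conditions: NIS (1.2 equiv), TFA (0.3 equiv), MeCN, rt
Reagents that add atoms: N-iodosuccinimide, O=C1CCC(=O)N1I
Why: Electrophilic aromatic iodination can only take the one remaining ring position, C5 between the two benzyl ethers and para to the free OH, which later becomes C6 of the flavone.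

Step 3
Reactants: 3 1-[4,6-bis(benzyloxy)-3-bromo-2-hydroxy-5-iodophenyl]ethanone; 4 4-(benzyloxy)benzoyl chloride
Product: 5 1-[4,6-bis(benzyloxy)-3-bromo-2-hydroxy-5-iodophenyl]-3-[4-(benzyloxy)phenyl]propane-1,3-dione
Conditions: LiN(SiMe3)2 (3.2 equiv), THF, −78 °C; then 4, −78 °C to rt; aq HCl work-up
Reagents that add atoms: none
Why: One-pot Baker–Venkataraman-type C-aroylation of the lithium phenoxide–enolate gives the β-diketone directly, and the aryl bromide and iodide are inert to the amide base.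

Step 4
Reactants: 6 4-(benzyloxy)-3-bromobenzaldehyde; 5 1-[4,6-bis(benzyloxy)-3-bromo-2-hydroxy-5-iodophenyl]-3-[4-(benzyloxy)phenyl]propane-1,3-dione
Product: 8 4-(benzyloxy)-3-{2,6-bis(benzyloxy)-3-bromo-4-hydroxy-5-[3-(4-(benzyloxy)phenyl)-3-oxopropanoyl]phenyl}benzaldehyde, via aryl pinacol boronate 7 (not isolated)
Conditions: 6, B2pin2 (1.05 equiv), Pd2(dba)3 (2 mol%), XPhos (8 mol%), KOAc, dioxane, 100 °C; then 5 (0.9 equiv), aq K3PO4 (5 equiv), 90 °C
Reagents that add atoms: none
Why: Miyaura borylation of the unhindered bromide followed by Suzuki–Miyaura coupling in the same flask works because zerovalent palladium inserts into the C–I bond far faster than into the electron-rich C–Br bond next to the phenoxide, and XPhos copes with the three ortho substituents of the new biaryl.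

Step 5
Reactants: 9 1-(2,4-dihydroxy-6-methoxyphenyl)ethanone
Product: 10 1-[4-(benzyloxy)-2-hydroxy-6-methoxyphenyl]ethanone
Conditions: BnBr (1.05 equiv), K2CO3 (1.1 equiv), acetone, reflux
Reagents that add atoms: benzyl bromide, BrCc1ccccc1
Why: Williamson etherification alkylates only the 4-OH, because the 2-OH is held in a hydrogen bond to the ketone.

Step 6
Reactants: 8 4-(benzyloxy)-3-{2,6-bis(benzyloxy)-3-bromo-4-hydroxy-5-[3-(4-(benzyloxy)phenyl)-3-oxopropanoyl]phenyl}benzaldehyde; 10 1-[4-(benzyloxy)-2-hydroxy-6-methoxyphenyl]ethanone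
Product: 11 (E)-chalcone β-diketone 1-{2,4-bis(benzyloxy)-3-[2-(benzyloxy)-5-((E)-3-(4-(benzyloxy)-2-hydroxy-6-methoxyphenyl)-3-oxoprop-1-enyl)phenyl]-5-bromo-6-hydroxyphenyl}-3-[4-(benzyloxy)phenyl]propane-1,3-dione
Conditions: KOH (50% aq, 15 equiv), EtOH–THF (2:1), 0 °C to rt, 36 h; then cold 1 M HCl to pH 5
Reagents that add atoms: none
Why: Claisen–Schmidt aldol condensation is cross-selective because only 10 has an enolisable methyl ketone and only 8 an aldehyde, the β-diketone sits as its inert enolate as it does under Baker–Venkataraman conditions, the chalcone phenoxide does not cyclise in strong base, and E1cB dehydration gives the E-alkene.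

Step 7
Reactants: 11 (E)-chalcone β-diketone
Product: 13 5,7-bis(benzyloxy)-6-{2-(benzyloxy)-5-[(2S)-7-(benzyloxy)-5-methoxy-4-oxochroman-2-yl]phenyl}-2-[4-(benzyloxy)phenyl]-8-bromo-4H-chromen-4-one, via (2S)-flavanone β-diketone 12 (not isolated)
Conditions: quinidine- or quinine-derived 9-epi-thiourea 1-[3,5-bis(trifluoromethyl)phenyl]-3-(6'-methoxycinchonan-9-yl)thiourea (20 mol%; the pseudo-enantiomer that gives the (2S) product), toluene–CH2Cl2 (4:1), −20 °C to rt, 48 h; then TsOH·H2O (0.6 equiv), 40 °C, 3 h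
Reagents that add atoms: none
Why: Proposed new method: the quinuclidine nitrogen activates the 2'-OH while the thiourea binds the enone carbonyl, so the phenol adds 6-endo to one face of the alkene and sets C2 as S (closest known reaction: cinchona–thiourea oxa-Michael cyclisation of 2'-hydroxychalcones to flavanones; the sense is first checked on the chalcone from 10 and benzaldehyde), the 6'-methoxy group twists the enone so closure is fast and not reversed, and after the catalyst is protonated the o-hydroxy β-diketone, whose only free OH is the one para to the biaryl carbon, cyclodehydrates to the 6-aryl flavone (closest known reaction: acid cyclodehydration of Baker–Venkataraman diketones), so both pyranone rings form in one flask.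

Step 8
Reactants: 13 5,7-bis(benzyloxy)-6-{2-(benzyloxy)-5-[(2S)-7-(benzyloxy)-5-methoxy-4-oxochroman-2-yl]phenyl}-2-[4-(benzyloxy)phenyl]-8-bromo-4H-chromen-4-one
Product: 14 5,7-dihydroxy-6-{2-hydroxy-5-[(2S)-7-hydroxy-5-methoxy-4-oxochroman-2-yl]phenyl}-2-(4-hydroxyphenyl)-4H-chromen-4-one (CNP0332590.1)
Conditions: H2 (1 atm), 10% Pd/C, NaOAc (1.5 equiv), EtOAc–MeOH (1:1), rt; stopped at full conversion
Reagents that add atoms: none
Why: Catalytic hydrogenolysis removes the five benzyl ethers and the aryl bromide (hydrodehalogenation) under near-neutral conditions, NaOAc takes up the HBr so the flavanone centre is not opened and scrambled, and the flavone C2=C3 bond and both ketones survive at 1 atm.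

## Compound list

1 | 1-[2,4-bis(benzyloxy)-6-hydroxyphenyl]ethanone | CC(=O)c1c(O)cc(OCc2ccccc2)cc1OCc1ccccc1 | starting material
2 | 1-[4,6-bis(benzyloxy)-3-bromo-2-hydroxyphenyl]ethanone | CC(=O)c1c(O)c(Br)c(OCc2ccccc2)cc1OCc1ccccc1 | intermediate
3 | 1-[4,6-bis(benzyloxy)-3-bromo-2-hydroxy-5-iodophenyl]ethanone | CC(=O)c1c(O)c(Br)c(OCc2ccccc2)c(I)c1OCc1ccccc1 | intermediate
4 | 4-(benzyloxy)benzoyl chloride | O=C(Cl)c1ccc(OCc2ccccc2)cc1 | starting material
5 | 1-[4,6-bis(benzyloxy)-3-bromo-2-hydroxy-5-iodophenyl]-3-[4-(benzyloxy)phenyl]propane-1,3-dione | O=C(CC(=O)c1ccc(OCc2ccccc2)cc1)c1c(O)c(Br)c(OCc2ccccc2)c(I)c1OCc1ccccc1 | intermediate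
6 | 4-(benzyloxy)-3-bromobenzaldehyde | O=Cc1ccc(OCc2ccccc2)c(Br)c1 | starting material
7 | 4-(benzyloxy)-3-(4,4,5,5-tetramethyl-1,3,2-dioxaborolan-2-yl)benzaldehyde | O=Cc1ccc(OCc2ccccc2)c(B2OC(C)(C)C(C)(C)O2)c1 | intermediate
8 | 4-(benzyloxy)-3-{2,6-bis(benzyloxy)-3-bromo-4-hydroxy-5-[3-(4-(benzyloxy)phenyl)-3-oxopropanoyl]phenyl}benzaldehyde | O=Cc1ccc(OCc2ccccc2)c(c1)-c1c(OCc2ccccc2)c(Br)c(O)c(C(=O)CC(=O)c2ccc(OCc3ccccc3)cc2)c1OCc1ccccc1 | intermediate
9 | 1-(2,4-dihydroxy-6-methoxyphenyl)ethanone | CC(=O)c1c(O)cc(O)cc1OC | starting material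
10 | 1-[4-(benzyloxy)-2-hydroxy-6-methoxyphenyl]ethanone | CC(=O)c1c(O)cc(OCc2ccccc2)cc1OC | intermediate
11 | (E)-chalcone β-diketone: 1-{2,4-bis(benzyloxy)-3-[2-(benzyloxy)-5-((E)-3-(4-(benzyloxy)-2-hydroxy-6-methoxyphenyl)-3-oxoprop-1-enyl)phenyl]-5-bromo-6-hydroxyphenyl}-3-[4-(benzyloxy)phenyl]propane-1,3-dione | COc1cc(OCc2ccccc2)cc(O)c1C(=O)/C=C/c1ccc(OCc2ccccc2)c(c1)-c1c(OCc2ccccc2)c(Br)c(O)c(C(=O)CC(=O)c2ccc(OCc3ccccc3)cc2)c1OCc1ccccc1 | intermediate
12 | (2S)-flavanone β-diketone: 1-{2,4-bis(benzyloxy)-3-[2-(benzyloxy)-5-((2S)-7-(benzyloxy)-5-methoxy-4-oxochroman-2-yl)phenyl]-5-bromo-6-hydroxyphenyl}-3-[4-(benzyloxy)phenyl]propane-1,3-dione | COc1cc(OCc2ccccc2)cc2c1C(=O)C[C@@H](c1ccc(OCc3ccccc3)c(c1)-c1c(OCc3ccccc3)c(Br)c(O)c(C(=O)CC(=O)c3ccc(OCc4ccccc4)cc3)c1OCc1ccccc1)O2 | intermediate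
13 | 5,7-bis(benzyloxy)-6-{2-(benzyloxy)-5-[(2S)-7-(benzyloxy)-5-methoxy-4-oxochroman-2-yl]phenyl}-2-[4-(benzyloxy)phenyl]-8-bromo-4H-chromen-4-one | COc1cc(OCc2ccccc2)cc2c1C(=O)C[C@@H](c1ccc(OCc3ccccc3)c(c1)-c1c(OCc3ccccc3)c(Br)c3oc(-c4ccc(OCc5ccccc5)cc4)cc(=O)c3c1OCc1ccccc1)O2 | intermediate
14 | 5,7-dihydroxy-6-{2-hydroxy-5-[(2S)-7-hydroxy-5-methoxy-4-oxochroman-2-yl]phenyl}-2-(4-hydroxyphenyl)-4H-chromen-4-one | COc1cc(O)cc2c1C(=O)C[C@@H](c1ccc(O)c(-c3c(O)cc4oc(-c5ccc(O)cc5)cc(=O)c4c3O)c1)O2 | target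

## Step count and risks

Total steps: 8. Longest linear sequence: 7 (steps 1, 2, 3, 4, 6, 7, 8 from 1); step 5 is the side branch.

The three steps most likely to fail:

Step 7 is the most exposed. The chalcone is not activated, the substrate is large, the acidic diketone may tie up the basic catalyst, and the acid stage may erode the enantiomeric excess. The fallback sets out from 11 and comes back at 13. Both rings are closed without stereocontrol (NaOAc, EtOH, reflux; then TsOH·H2O) to give the racemic pentabenzyl bromo-biflavonoid F1. F1 is then resolved by asymmetric transfer hydrogenation with RuCl(p-cymene)[(R,R)-TsDPEN] in HCO2H–Et3N, stopped near half conversion. This reduces the (2R)-flavanone to the cis-(2R,4R)-flavan-4-ol F2, which is removed on silica, and leaves (2S)-13 in at most half the mass. The sense is checked on the model flavanone from 10 and benzaldehyde first. This replaces asymmetric catalysis by a kinetic resolution.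

Step 6 is the second risk. The β-diketone of 8 may undergo Knoevenagel condensation with the aldehyde or retro-Claisen cleavage in KOH. The fallback sets out from 8 and comes back at 13. The diketone is removed first by cyclodehydration (TsOH·H2O, toluene, 60 °C) to the flavone aldehyde F3. Claisen–Schmidt condensation of F3 with 10 (KOH, EtOH–THF) gives the chalcone flavone F4. The thiourea-catalysed oxa-Michael step, now closing only the flavanone ring, gives 13.

Step 4 is the third risk. The coupling is hindered, and the chelating diketone and free phenol of 5 may slow the catalyst or give premature ring closure. The fallback sets out from 5 and comes back at 13. 5 is cyclodehydrated (TsOH·H2O, toluene, 60 °C) to the 8-bromo-6-iodoflavone F5. F5 is coupled with boronate 7, prepared separately from 6 and isolated, using Pd(OAc)2/SPhos and K3PO4 in toluene–water. This gives the flavone aldehyde F3, and the route then runs through the chalcone flavone F4 to 13 as described for step 6. Here the biaryl bond is made on a closed, diketone-free flavone.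

Further compounds

F1 | step 7 | racemic 5,7-bis(benzyloxy)-6-{2-(benzyloxy)-5-[7-(benzyloxy)-5-methoxy-4-oxochroman-2-yl]phenyl}-2-[4-(benzyloxy)phenyl]-8-bromo-4H-chromen-4-one | COc1cc(OCc2ccccc2)cc2c1C(=O)CC(c1ccc(OCc3ccccc3)c(c1)-c1c(OCc3ccccc3)c(Br)c3oc(-c4ccc(OCc5ccccc5)cc4)cc(=O)c3c1OCc1ccccc1)O2
F2 | step 7 | 5,7-bis(benzyloxy)-6-{2-(benzyloxy)-5-[(2R,4R)-7-(benzyloxy)-4-hydroxy-5-methoxychroman-2-yl]phenyl}-2-[4-(benzyloxy)phenyl]-8-bromo-4H-chromen-4-one | COc1cc(OCc2ccccc2)cc2c1[C@H](O)C[C@H](c1ccc(OCc3ccccc3)c(c1)-c1c(OCc3ccccc3)c(Br)c3oc(-c4ccc(OCc5ccccc5)cc4)cc(=O)c3c1OCc1ccccc1)O2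
F3 | step 6 | 4-(benzyloxy)-3-{5,7-bis(benzyloxy)-2-[4-(benzyloxy)phenyl]-8-bromo-4-oxo-4H-chromen-6-yl}benzaldehyde | O=Cc1ccc(OCc2ccccc2)c(c1)-c1c(OCc2ccccc2)c(Br)c2oc(-c3ccc(OCc4ccccc4)cc3)cc(=O)c2c1OCc1ccccc1
F4 | step 6 | 5,7-bis(benzyloxy)-6-{2-(benzyloxy)-5-[(E)-3-(4-(benzyloxy)-2-hydroxy-6-methoxyphenyl)-3-oxoprop-1-enyl]phenyl}-2-[4-(benzyloxy)phenyl]-8-bromo-4H-chromen-4-one | COc1cc(OCc2ccccc2)cc(O)c1C(=O)/C=C/c1ccc(OCc2ccccc2)c(c1)-c1c(OCc2ccccc2)c(Br)c2oc(-c3ccc(OCc4ccccc4)cc3)cc(=O)c2c1OCc1ccccc1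
F5 | step 4 | 5,7-bis(benzyloxy)-2-[4-(benzyloxy)phenyl]-8-bromo-6-iodo-4H-chromen-4-one | O=c1cc(-c2ccc(OCc3ccccc3)cc2)oc2c(Br)c(OCc3ccccc3)c(I)c(OCc3ccccc3)c12
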